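**Plan**

- Retrosynthesis: the last two operations only adjust oxidation state and protection (ring A O‑demethylation; benzylic OMe → C=O). Before that, the pyran ring is cut at two bonds, benzylic carbon–CH2 and O–CMe2, which gives a depsidone carrying a ring B salicylaldehyde plus 2‑methylpropene.
- Enabling feature: on ring B the pyranone oxygen (on C‑7) and the chromanone carbonyl carbon (on C‑8) sit on neighbouring ring carbons. This O–C7–C8–C unit is an ortho‑hydroxybenzaldehyde which, at acetal level, is the four‑atom heterodiene of a methoxy ortho‑quinone methide.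
- Further cuts: ring B formyl (ortho‑formylation), lactone C(=O)–O (lactonisation), ring B lactone oxygen (para‑oxidation of a phenol), diaryl ether (SNAr of orcinol on a ring A fluoride flanked by formyl and ester), and ring A substituents back to 3,5‑difluorotoluene.
- Forward order: ring A is functionalised, the diaryl ether joins ring B, the seven‑membered dioxepinone closes, the pyran ring closes (key step), then oxidation and deprotection.
- Stereochemistry: the target is achiral. The single stereocentre made in the key step (the methoxy‑bearing benzylic carbon) is racemic and is erased when it becomes the ketone.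

Key step: step 10

Remark: depsidone locants follow 11H‑dibenzo[b,e][1,4]dioxepin‑11‑one (ring A = C‑1 to C‑4 on the carbonyl side, ring B = C‑6 to C‑9, O‑5 ether, O‑10 lactone oxygen). The ring A formyl group is deliberately kept free through the key step; the risk this carries is treated at the end.

**Route**

Step 1
Reactants: 1 3,5-difluorotoluene
Product: 3 2,6-difluoro-4-methylbenzaldehyde, via 2,6-difluoro-4-methylphenyllithium 2 (not isolated)
Conditions: n-BuLi, THF, −78 °C; then DMF, −78 → 0 °C; aq. HCl
Reagents that add atoms: N,N-dimethylformamide, CN(C)C=O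
Why: The C–H flanked by both fluorines is the most acidic position, so ortho-lithiation followed by formylation with DMF should give one aldehyde.

Step 2
Reactants: 3 2,6-difluoro-4-methylbenzaldehyde
Product: 4 2-fluoro-6-methoxy-4-methylbenzaldehyde
Conditions: NaOMe (1.05 equiv), MeOH, 0 °C → rt
Reagents that add atoms: sodium methoxide, C[O-].[Na+]
Why: SNAr at a fluoride ortho to the formyl group, where the first methoxy group deactivates the ring towards a second substitution, so mono-substitution of the symmetric difluoride is expected.

Step 3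
Reactants: 4 2-fluoro-6-methoxy-4-methylbenzaldehyde
Product: 5 3-bromo-2-fluoro-6-methoxy-4-methylbenzaldehyde
Conditions: NBS, MeCN, 0 °C → rt, dark
Reagents that add atoms: N-bromosuccinimide, O=C1CCC(=O)N1Br
Why: Electrophilic aromatic bromination should go para to the methoxy group, at the position flanked by the small fluorine and the methyl group, which is both the electronically and the sterically preferred site.

Step 4
Reactants: 5 3-bromo-2-fluoro-6-methoxy-4-methylbenzaldehyde
Product: 6 benzyl 2-fluoro-3-formyl-4-methoxy-6-methylbenzoate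
Conditions: Pd(OAc)2 (cat.), Xantphos, CO (1 atm), BnOH, Et3N, toluene, 90 °C
Reagents that add atoms: carbon monoxide, [C-]#[O+]; benzyl alcohol, OCc1ccccc1
Why: Palladium-catalysed alkoxycarbonylation of an aryl bromide with a wide-bite-angle diphosphine works at atmospheric CO pressure on ortho-substituted bromides, and the amine base is too weak to displace the fluoride.

Step 5
Reactants: 6 benzyl 2-fluoro-3-formyl-4-methoxy-6-methylbenzoate; 7 orcinol
Product: 8 benzyl 3-formyl-2-(3-hydroxy-5-methylphenoxy)-4-methoxy-6-methylbenzoate
Conditions: orcinol (3 equiv), K2CO3, DMF, rt → 40 °C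
Reagents that add atoms: none
Why: SNAr of a phenoxide on a fluoride activated by an ortho formyl and an ortho ester group, with excess of the symmetric diphenol securing mono-arylation.

Step 6
Reactants: 8 benzyl 3-formyl-2-(3-hydroxy-5-methylphenoxy)-4-methoxy-6-methylbenzoate
Product: 9 benzyl 3-formyl-4-methoxy-6-methyl-2-[(5-methyl-3,6-dioxocyclohexa-1,4-dien-1-yl)oxy]benzoate
Conditions: (KSO3)2NO (2.5 equiv), aq. KH2PO4, acetone–H2O, rt
Reagents that add atoms: potassium nitrosodisulfonate, [K+].[K+].[O-]S(=O)(=O)N([O])S(=O)(=O)[O-]
Why: Teuber oxidation of a phenol with a free para position gives the para-quinone, as known for 3-alkoxy-5-methylphenols, which places the new oxygen between the methyl group and the ether bridge.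

Step 7
Reactants: 9 the aryloxyquinone benzyl ester
Product: 11 2-(2,5-dihydroxy-3-methylphenoxy)-3-formyl-4-methoxy-6-methylbenzoic acid, via hydroquinone benzyl ester 10 (not isolated)
Conditions: H2 (1 atm), Pd/C, EtOAc, rt; filtered under argon and used directly
Reagents that add atoms: none
Why: Catalytic hydrogenation reduces the quinone to the hydroquinone and hydrogenolysis cleaves the benzyl ester, while a hindered, doubly ortho-oxygenated aryl aldehyde should survive in neutral ethyl acetate, as is usual in depside chemistry.

Step 8
Reactants: 11 2-(2,5-dihydroxy-3-methylphenoxy)-3-formyl-4-methoxy-6-methylbenzoic acid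
Product: 12 7-hydroxy-3-methoxy-1,9-dimethyl-11-oxo-11H-dibenzo[b,e][1,4]dioxepine-4-carbaldehyde
Conditions: DCC, DMAP (cat.), THF, high dilution, 0 °C → rt, argon
Reagents that add atoms: none
Why: Carbodiimide (Steglich-type) lactonisation, the classical depsidone closure, in which only the hydroxyl ortho to the ether bridge can reach the carboxyl group, so the seven-membered lactone forms and the remote hydroxyl stays free.

Step 9
Reactants: 12 the depsidone phenol
Product: 14 7-hydroxy-3-methoxy-1,9-dimethyl-11-oxo-11H-dibenzo[b,e][1,4]dioxepine-4,8-dicarbaldehyde, via 8-hydroxymethyl phenol 13 (not isolated)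
Conditions: MgCl2, Et3N, (CH2O)n, THF, reflux; aq. HCl
Reagents that add atoms: paraformaldehyde (as formaldehyde), C=O
Why: Casnati–Skattebøl ortho-formylation through the magnesium phenoxide (hydroxymethylation, then hydride transfer to a second formaldehyde), expected at C-8 because this ortho position is also para to the ether oxygen O-5, the orcinol-to-orcylaldehyde pattern.

Step 10
Reactants: 14 the ring B salicylaldehyde depsidone; 15 2-methylpropene
Product: 19 racemic 4-methoxy-2,2-dimethylchroman-fused depsidone (pyran ring O–CMe2–CH2–CH(OMe) spanning O-7 and C-8; ring A 3-OMe and 4-CHO), via bis(dimethyl acetal) 16 (not isolated), via methoxy ortho-quinone methide 17 (not isolated), via ring A acetal of the chroman 18 (not isolated)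
Conditions: HC(OMe)3 (4 equiv), TfOH (10 mol%), 2-methylpropene (excess, condensed), CH2Cl2, −20 °C → rt, sealed tube; then 1 M HCl, THF, 0 °C
Reagents that add atoms: trimethyl orthoformate, COC(OC)OC; water, O
Why: Acid and orthoformate turn both formyl groups into dimethyl acetals; the ring B acetal, next to the free 7-OH, loses methanol to the methoxy ortho-quinone methide 17 (O-protonated: a 2-hydroxybenzyl oxocarbenium ion), and 2-methylpropene attacks its exocyclic carbon with the CH2 terminus to give a tertiary cation that the ring oxygen captures. This is the known acid-catalysed three-component chroman synthesis from a salicylaldehyde, an orthoformate and an alkene, a polar inverse-demand oxa-(4+2) cycloaddition. The pyran ring closes as a six-membered ring in (4+2) fashion, C–C bond first and O–CMe2 bond second, so the oxygen ends on the dimethyl carbon (Markovnikov). The new stereocentre at the methoxy-bearing benzylic carbon forms as a racemate; nothing in the substrate biases it and no control is needed, because step 11 makes this carbon the carbonyl. The step needs chemoselectivity between the two formyl groups: only ring B has the ortho hydroxyl that closes the ring and makes alkene capture irreversible, whereas the ring A acetal (OMe in that position) can add the alkene only reversibly and is returned to the aldehyde by the mild acid work-up. Low temperature and catalytic acid should keep the benzylic ether of the product from re-ionising.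

Step 11
Reactants: 19 the racemic 4-methoxychroman depsidone
Product: 21 3-O-methylmollicellin B (2,2-dimethylchroman-4-one-fused depsidone; ring A 3-OMe and 4-CHO), via methyl hemiketal 20 (not isolated)
Conditions: DDQ (2 equiv), CH2Cl2–H2O (10:1), rt → 40 °C
Reagents that add atoms: water, O
Why: DDQ benzylic oxidation by hydride abstraction from the C–H activated by the ortho pyran oxygen and the para ether oxygen, then water capture and loss of methanol, the same reaction type as oxidative cleavage of alkoxybenzyl ethers, and it removes the stereocentre.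

Step 12
Reactants: 21 3-O-methylmollicellin B
Product: 23 mollicellin B, via aryloxydichloroborane 22 (not isolated)
Conditions: BCl3 (1 M in CH2Cl2), CH2Cl2, −78 → 0 °C; H2O
Reagents that add atoms: none
Why: Chelation-controlled O-demethylation, in which boron bridges the formyl oxygen and the adjacent methoxy oxygen so that chloride removes only this methyl group; the pyran oxygen cannot chelate with the chromanone carbonyl, and the lactone tolerates the Lewis acid.

**Compound list**

1 | 3,5-difluorotoluene | Cc1cc(F)cc(F)c1 | starting material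
2 | 2,6-difluoro-4-methylphenyllithium (not isolated) | Cc1cc(F)c([Li])c(F)c1 | intermediate
3 | 2,6-difluoro-4-methylbenzaldehyde | Cc1cc(F)c(C=O)c(F)c1 | intermediate
4 | 2-fluoro-6-methoxy-4-methylbenzaldehyde | COc1cc(C)cc(F)c1C=O | intermediate
5 | 3-bromo-2-fluoro-6-methoxy-4-methylbenzaldehyde | COc1cc(C)c(Br)c(F)c1C=O | intermediate
6 | benzyl 2-fluoro-3-formyl-4-methoxy-6-methylbenzoate | COc1cc(C)c(C(=O)OCc2ccccc2)c(F)c1C=O | intermediate
7 | orcinol (5-methylbenzene-1,3-diol) | Cc1cc(O)cc(O)c1 | starting material
8 | benzyl 3-formyl-2-(3-hydroxy-5-methylphenoxy)-4-methoxy-6-methylbenzoate | COc1cc(C)c(C(=O)OCc2ccccc2)c(Oc2cc(C)cc(O)c2)c1C=O | intermediate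
9 | benzyl 3-formyl-4-methoxy-6-methyl-2-[(5-methyl-3,6-dioxocyclohexa-1,4-dien-1-yl)oxy]benzoate | COc1cc(C)c(C(=O)OCc2ccccc2)c(OC2=CC(=O)C=C(C)C2=O)c1C=O | intermediate
10 | benzyl 2-(2,5-dihydroxy-3-methylphenoxy)-3-formyl-4-methoxy-6-methylbenzoate (not isolated) | COc1cc(C)c(C(=O)OCc2ccccc2)c(Oc2cc(O)cc(C)c2O)c1C=O | intermediate
11 | 2-(2,5-dihydroxy-3-methylphenoxy)-3-formyl-4-methoxy-6-methylbenzoic acid | COc1cc(C)c(C(=O)O)c(Oc2cc(O)cc(C)c2O)c1C=O | intermediate
12 | 7-hydroxy-3-methoxy-1,9-dimethyl-11-oxo-11H-dibenzo[b,e][1,4]dioxepine-4-carbaldehyde | Cc1cc(OC)c(C=O)c2c1C(=O)Oc1c(C)cc(O)cc1O2 | intermediate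
13 | 7-hydroxy-8-(hydroxymethyl)-3-methoxy-1,9-dimethyl-11-oxo-11H-dibenzo[b,e][1,4]dioxepine-4-carbaldehyde (not isolated) | Cc1cc(OC)c(C=O)c2c1C(=O)Oc1c(C)c(CO)c(O)cc1O2 | intermediate
14 | 7-hydroxy-3-methoxy-1,9-dimethyl-11-oxo-11H-dibenzo[b,e][1,4]dioxepine-4,8-dicarbaldehyde | Cc1cc(OC)c(C=O)c2c1C(=O)Oc1c(C)c(C=O)c(O)cc1O2 | intermediate
15 | 2-methylpropene | CC(C)=C | starting material
16 | bis(dimethyl acetal) of 14 (not isolated) | Cc1cc(OC)c(C(OC)OC)c2c1C(=O)Oc1c(C)c(C(OC)OC)c(O)cc1O2 | intermediate
17 | ring B methoxy ortho-quinone methide, ring A dimethyl acetal (not isolated) | Cc1cc(OC)c(C(OC)OC)c2c1C(=O)OC1=C(C)C(=COC)C(=O)C=C1O2 | intermediate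
18 | racemic 4-methoxychroman depsidone, ring A dimethyl acetal (not isolated) | Cc1cc(OC)c(C(OC)OC)c2c1C(=O)Oc1c(cc3c(c1C)C(OC)CC(C)(C)O3)O2 | intermediate
19 | racemic 4-methoxy-2,2-dimethylchroman-fused depsidone, ring A 3-OMe, 4-CHO | Cc1cc(OC)c(C=O)c2c1C(=O)Oc1c(cc3c(c1C)C(OC)CC(C)(C)O3)O2 | intermediate
20 | racemic methyl hemiketal at the chroman benzylic carbon (not isolated) | Cc1cc(OC)c(C=O)c2c1C(=O)Oc1c(cc3c(c1C)C(O)(OC)CC(C)(C)O3)O2 | intermediate
21 | 3-O-methylmollicellin B | Cc1cc(OC)c(C=O)c2c1C(=O)Oc1c(cc3c(c1C)C(=O)CC(C)(C)O3)O2 | intermediate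
22 | ring A aryloxydichloroborane of mollicellin B (not isolated) | Cc1cc(OB(Cl)Cl)c(C=O)c2c1C(=O)Oc1c(cc3c(c1C)C(=O)CC(C)(C)O3)O2 | intermediate
23 | mollicellin B (achiral) | Cc1cc(O)c(C=O)c2c1C(=O)Oc1c(cc3c(c1C)C(=O)CC(C)(C)O3)O2 | target

**Step count and risks**

Total steps: 12. Longest linear sequence: 12 steps (1 → 23); orcinol and 2-methylpropene enter as single building blocks.

Steps most likely to fail:

1. Step 10. The ring A dimethyl acetal should ionise to an oxocarbenium ion of similar stability to the ring B one and may capture 2-methylpropene in a Prins-type addition. In addition, the strong acid may oligomerise the alkene or re-ionise the benzylic ether of the product. The fallback removes the second ionisable carbon before the cycloaddition. Setting out from 12, propane-1,3-dithiol and BF3·OEt2 (CH2Cl2, 0 °C) convert the ring A formyl group into the 1,3-dithiane of the depsidone phenol F1. Formylation with MgCl2/Et3N/(CH2O)n as in step 9 gives the ring B salicylaldehyde with ring A dithiane F2. The same orthoformate/acid/2-methylpropene cycloaddition, now with one reactive carbon only, gives the methoxychroman with ring A dithiane F3. MeI and CaCO3 in aqueous MeCN (40 °C) then hydrolyse the thioacetal, and the route is rejoined at 19.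

2. Step 9. Formylation may go to the other ortho position (C-6, between the hydroxyl and O-5) or to both, and the methanol and amine present may open the lactone. The fallback brings the formyl carbon in with the ring B building block, so its position is fixed. Setting out from 6, SNAr with commercial 2,4-dihydroxy-6-methylbenzaldehyde (K2CO3, DMF), which reacts through its non-chelated 4-hydroxyl, gives benzyl 3-formyl-2-(4-formyl-3-hydroxy-5-methylphenoxy)-4-methoxy-6-methylbenzoate F4. Elbs persulfate oxidation (K2S2O8, aq. NaOH, 0 °C → rt) hydroxylates para to the phenol via the potassium aryl sulfate F5, which warm dilute HCl hydrolyses to the hydroquinone dialdehyde benzyl ester F6. Hydrogenolysis (H2, Pd/C, EtOAc) gives the hydroquinone dialdehyde acid F7, and DCC lactonisation as in step 8 rejoins the route at 14.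

3. Step 11. Hydride abstraction may be slow because ring B also carries the electron-withdrawing acyloxy group, so that forcing conditions lead to elimination to the chromene or attack at other benzylic positions. The fallback replaces hydride abstraction by solvolysis and alcohol oxidation. Setting out from 19, aqueous acid (TFA, THF–H2O, 0 °C → rt) exchanges the benzylic methoxy group for hydroxyl by an SN1 process to give the racemic chroman-4-ol F8, and Dess–Martin periodinane (NaHCO3, CH2Cl2) oxidises it to the ketone, rejoining the route at 21.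

**Further compounds**

F1 | step 10 | 4-(1,3-dithian-2-yl)-7-hydroxy-3-methoxy-1,9-dimethyl-11H-dibenzo[b,e][1,4]dioxepin-11-one | Cc1cc(OC)c(C3SCCCS3)c2c1C(=O)Oc1c(C)cc(O)cc1O2
F2 | step 10 | 4-(1,3-dithian-2-yl)-7-hydroxy-3-methoxy-1,9-dimethyl-11-oxo-11H-dibenzo[b,e][1,4]dioxepine-8-carbaldehyde | Cc1cc(OC)c(C3SCCCS3)c2c1C(=O)Oc1c(C)c(C=O)c(O)cc1O2
F3 | step 10 | racemic 4-methoxy-2,2-dimethylchroman-fused depsidone with ring A 1,3-dithiane | Cc1cc(OC)c(C4SCCCS4)c2c1C(=O)Oc1c(cc3c(c1C)C(OC)CC(C)(C)O3)O2
F4 | step 9 | benzyl 3-formyl-2-(4-formyl-3-hydroxy-5-methylphenoxy)-4-methoxy-6-methylbenzoate | COc1cc(C)c(C(=O)OCc2ccccc2)c(Oc2cc(C)c(C=O)c(O)c2)c1C=O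
F5 | step 9 | potassium aryl sulfate of the Elbs oxidation (sulfate para to the phenol, not isolated) | COc1cc(C)c(C(=O)OCc2ccccc2)c(Oc2cc(O)c(C=O)c(C)c2OS(=O)(=O)[O-])c1C=O.[K+]
F6 | step 9 | benzyl 2-(4-formyl-2,5-dihydroxy-3-methylphenoxy)-3-formyl-4-methoxy-6-methylbenzoate | COc1cc(C)c(C(=O)OCc2ccccc2)c(Oc2cc(O)c(C=O)c(C)c2O)c1C=O
F7 | step 9 | 2-(4-formyl-2,5-dihydroxy-3-methylphenoxy)-3-formyl-4-methoxy-6-methylbenzoic acid | COc1cc(C)c(C(=O)O)c(Oc2cc(O)c(C=O)c(C)c2O)c1C=O
F8 | step 11 | racemic 4-hydroxy-2,2-dimethylchroman-fused depsidone, ring A 3-OMe, 4-CHO | Cc1cc(OC)c(C=O)c2c1C(=O)Oc1c(cc3c(c1C)C(O)CC(C)(C)O3)O2
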